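**Plan**

1. Numbering follows the skeleton: C1 (CH–OAc), C2, C3 (C(CH3)OAc), C4, C5 (fusion CH), C6, C7 (C=O), C8=C9, C10, C11, N12, C13–C15, C16 (quaternary). Ring A is C1–C5 + C16, ring B is C5–C8 + C16, ring C is C8–C16.
2. Retrosynthetic cuts, in order: N12–H (from N–Ns), C8=C9 (from a C9 acetate), the O–acetyl bonds, N12–C11, N12–C13, C8–C9 (aldol), C3–CH3, C1–O, then C5–C6, and last ring A (annulation at C16).
3. Forward order of rings: A (Robinson annulation, then dehydrogenation), B (intramolecular Michael addition), C (Mitsunobu closure of the azonane). The C8=C9 bond is released only inside ring C.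
4. Enabling feature: in ring A the quaternary C16 lies para to C3. With C3 as carbonyl and C1=C2 and C4=C5 as double bonds, ring A is an achiral 4,4-disubstituted cyclohexa-2,5-dienone with two enantiotopic enone arms, and attack of C6 on C5 of one arm makes ring B.
5. Stereochemistry: C16 and C5 come from the chiral amine–thiourea catalyst, with the cis fusion enforced by the five-membered ring. C1–O comes from an epoxidation directed by a C3–OH, C3 from axial methyl delivery, and (E)-C8=C9 from the ring constraint.
6. Spectators: C13 is carried as a benzyl ether and the C6 activator as a benzyl ester, and both fall in one hydrogenolysis. N12 enters late as a sulfonamide, because an imide or carbamate nitrogen would not survive MeLi, iBu2AlH and LiN(iPr)2.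

Key step: step 7

Convention: the β face of ring A is the face that carries C6 and C8 (ring B). The α face carries H5 and the C15 chain and is the convex face of the cis-fused bicycle.

Assumption: the quinine-derived catalyst is taken to give the enantiomer drawn for 16. If the sense proves opposite, the quinidine-derived pseudo-enantiomer is used in step 7 and nothing else changes.

**Step 1**
Reactants: 1 5-(benzyloxy)pentan-1-ol
Product: 2 5-(benzyloxy)pentanal
Conditions: TEMPO (10 mol %), PhI(OAc)2, CH2Cl2, rt
Reagents that add atoms: none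
Why: Oxoammonium (TEMPO) oxidation of a primary alcohol should stop at the aldehyde and leave the benzyl ether untouched; no stereocentre is formed.

**Step 2**
Reactants: 2 5-(benzyloxy)pentanal; 3 tert-butyl bromoacetate
Product: 5 tert-butyl 6-(benzyloxy)-3-formylhexanoate (racemic), via enamine 4 (not isolated)
Conditions: iBu2NH, toluene, reflux (Dean–Stark); 3, MeCN, reflux; AcOH–H2O, rt
Reagents that add atoms: water, O (aldehyde oxygen of 5); diisobutylamine, CC(C)CNCC(C)C (amine part of 4 only)
Why: Stork enamine alkylation, in which the hindered enamine is alkylated at carbon by the reactive α-bromo ester and aqueous acid returns the aldehyde; the new centre is racemic and becomes the symmetric C16 of dienone 10.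

**Step 3**
Reactants: 5 tert-butyl 6-(benzyloxy)-3-formylhexanoate; 6 methyl vinyl ketone
Product: 8 tert-butyl 2-{1-[3-(benzyloxy)propyl]-4-oxocyclohex-2-en-1-yl}acetate (racemic), via keto aldehyde 7 (not isolated)
Conditions: KOH (0.2 equiv), EtOH, 0 °C to 50 °C
Reagents that add atoms: none
Why: Robinson annulation, in which Michael addition of the α-branched aldehyde to 6 creates the quaternary C16 and aldol condensation of 7 closes ring A; the racemic outcome is irrelevant.

**Step 4**
Reactants: 8 cyclohexenone tert-butyl ester
Product: 10 tert-butyl 2-{1-[3-(benzyloxy)propyl]-4-oxocyclohexa-2,5-dien-1-yl}acetate (achiral), via lithium dienolate 9 (not isolated)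
Conditions: LiN(iPr)2, THF, −78 °C; PhS(Cl)=NtBu, −78 °C
Reagents that add atoms: LiN(iPr)2, [Li+].CC(C)[N-]C(C)C (lithium of 9 only)
Why: Mukaiyama dehydrogenation, in which the kinetic cross-conjugated enolate 9 is captured at the α′ carbon by the sulfinimidoyl chloride and the adduct eliminates at low temperature; this spares the benzyl ether, which quinone oxidants would endanger, and the stereocentre vanishes as the ring becomes symmetric.

**Step 5**
Reactants: 10 dienone tert-butyl ester
Product: 11 2-{1-[3-(benzyloxy)propyl]-4-oxocyclohexa-2,5-dien-1-yl}acetic acid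
Conditions: TFA–CH2Cl2 (1:3), 0 °C to rt
Reagents that add atoms: none
Why: Acidolysis of a tert-butyl ester by loss of isobutene; the benzyl ether and the cross-conjugated dienone should tolerate short exposure to dilute TFA.

**Step 6**
Reactants: 11 dienone acetic acid; 12 Meldrum's acid; 13 benzyl alcohol
Product: 15 benzyl 4-{1-[3-(benzyloxy)propyl]-4-oxocyclohexa-2,5-dien-1-yl}-3-oxobutanoate (achiral dienone β-keto ester), via acyl Meldrum's acid 14 (not isolated)
Conditions: 12, DCC, DMAP, CH2Cl2, 0 °C to rt, aq. KHSO4 wash; 13, toluene, 90 °C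
Reagents that add atoms: none
Why: Oikawa–Yonemitsu β-keto ester synthesis, in which 12 is C-acylated and 14 is thermolysed to an acylketene that benzyl alcohol traps; the β-keto ester is therefore released without base and should not close prematurely to racemic material.

**Step 7**
Reactants: 15 achiral dienone β-keto ester
Product: 16 benzyl cis-3a-[3-(benzyloxy)propyl]-2,6-dioxo-2,3,3a,6,7,7a-hexahydro-1H-indene-1-carboxylate (H5 and the C15 chain α; C6 ester on the convex face, trans to C4)
Conditions: 1-[3,5-bis(trifluoromethyl)phenyl]-3-[(8α,9S)-6′-methoxycinchonan-9-yl]thiourea (10 mol %), toluene, −20 °C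
Reagents that add atoms: none
Why: The quinuclidine nitrogen removes a proton from C6, the only doubly activated CH2, while the thiourea N–H pair binds the C3 carbonyl; the ion-paired enolate then attacks C5 of one enone arm through C6 and the resulting dienolate is protonated at C4. This is an organocatalytic desymmetrizing intramolecular Michael addition of a stabilized carbon nucleophile to a 4,4-disubstituted cyclohexadienone, a known reaction class. Ring B (C5, C6, C7, C8, C16) closes in the 5-exo-trig mode. C16 and C5 are set together by the catalyst's choice between the enantiotopic arms C5=C4 and C1=C2, and their cis relation is fixed because the three-atom tether from C16 reaches C5 only on its own face; C6 is epimerizable and should settle with the ester on the convex face. The step needs enantiotopic-group selection, which two-point binding in a non-polar solvent at low temperature and the base-free history of 15 should secure. No regiochemical alternative exists, because C8 is not acidic enough and a second closure onto C1 would need a four-membered ring.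

**Step 8**
Reactants: 16 bicyclic enone β-keto ester
Product: 18 allylic alcohol (C3–OH β; C1=C2 kept; β-keto ester intact), via lithium enolate 17 (not isolated)
Conditions: LiN(SiMe3)2 (1.05 equiv), THF, −78 °C; iBu2AlH, −78 °C; aq. potassium sodium tartrate
Reagents that add atoms: LiN(SiMe3)2, [Li+].C[Si](C)(C)[N-][Si](C)(C)C (lithium of 17 only)
Why: Enolate protection followed by 1,2-reduction of the enone; the base removes only the C6 proton and enolate 17 resists hydride (and retro-Michael cleavage), while hydride reaches C3 from the convex α face, anti to the C5–C6 bond, which places the hydroxyl on the β face.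

**Step 9**
Reactants: 18 allylic alcohol
Product: 19 β-epoxy alcohol (C1–C2 oxirane and C3–OH all on the β face)
Conditions: VO(acac)2 (5 mol %), tBuOOH, CH2Cl2, 0 °C to rt
Reagents that add atoms: tert-butyl hydroperoxide, CC(C)(C)OO
Why: Hydroxyl-directed vanadium-catalysed epoxidation, in which oxygen is passed on within the vanadium alkoxide of the C3–OH; C1 and C2 are therefore oxygenated on the β face, a face that nucleophilic epoxidation of enone 16 (expected on the convex α face) would not reach.

**Step 10**
Reactants: 19 β-epoxy alcohol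
Product: 20 β-epoxy ketone (C3=O)
Conditions: Dess–Martin periodinane, CH2Cl2, 0 °C to rt
Reagents that add atoms: none
Why: Dess–Martin oxidation of a secondary alcohol under neutral conditions should return the C3 ketone without opening the oxirane; C1 and C2 are unaffected.

**Step 11**
Reactants: 20 β-epoxy ketone
Product: 21 β-hydroxy ketone (C1–OH β, C2H2, C3=O)
Conditions: SmI2 (2.2 equiv), THF–MeOH, −78 °C
Reagents that add atoms: none
Why: SmI2 reduction of an α,β-epoxy ketone, in which the C3 ketyl cleaves only the α C2–O bond and methanol protonates the samarium enolate; the regiochemistry is therefore inherent and the C1–O bond keeps its β configuration.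

**Step 12**
Reactants: 21 β-hydroxy ketone
Product: 22 C1 tert-butyldimethylsilyl ether
Conditions: TBSOTf, 2,6-lutidine, CH2Cl2, −78 °C to −20 °C
Reagents that add atoms: TBSOTf, CC(C)(C)[Si](C)(C)OS(=O)(=O)C(F)(F)F
Why: Silyl ether formation with a weak base at low temperature should protect the aldol-type hydroxyl against elimination and against the carbanion chemistry that follows; no stereocentre changes.

**Step 13**
Reactants: 22 silyloxy ketone
Product: 24 tertiary alcohol (C3–OH β and C3–CH3 α; cis to C1–OTBS), via lithium enolate 23 (not isolated)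
Conditions: MeAl(OAr)2, Ar = 2,6-tBu2-4-MeC6H2 (MAD, 3 equiv), toluene, −78 °C; MeLi (3 equiv), −78 °C
Reagents that add atoms: methyllithium, [Li]C (C3 methyl group; lithium of 23)
Why: Amphiphilic carbonyl alkylation with a bulky aluminium Lewis acid; the first MeLi turns the β-keto ester into the inert enolate 23, MAD occupies the open equatorial side of the C3 carbonyl in the ring-A chair (C1–OTBS and C5–C6 equatorial, C16–C8 axial), and MeLi should therefore enter axially from the α face to give the equatorial β-hydroxyl.

**Step 14**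
Reactants: 24 tertiary alcohol β-keto ester; 25 3-(tert-butyldimethylsilyloxy)propanal
Product: 27 C8 aldol adduct (C9–OH; mixture at C6/C8/C9), via trilithium trianion 26 (not isolated)
Conditions: LiN(iPr)2 (3.3 equiv), THF, −78 °C to 0 °C; 25, −78 °C; AcOH
Reagents that add atoms: LiN(iPr)2, [Li+].CC(C)[N-]C(C)C (lithium of 26 only)
Why: Weiler dianion aldol addition, in which the third equivalent of base can deprotonate only C8 once the alkoxide and the C6 enolate exist; this more basic terminus adds to the aldehyde, expected from the convex face, and the centres at C6, C8 and C9 are uncontrolled but are erased in steps 15 and 19.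

**Step 15**
Reactants: 27 aldol adduct
Product: 29 keto triol bis-silyl ether (C6H2; C13–OH free; C1–OTBS and C11–OTBS kept), via β-keto acid 28 (not isolated)
Conditions: H2 (1 atm), Pd/C, EtOAc, rt; then 45 °C
Reagents that add atoms: none
Why: One hydrogenolysis cleaves the benzyl ester and the benzyl ether, and β-keto acid 28 decarboxylates under neutral conditions that spare the aldol unit and the silyl ethers; no alkene is present at this stage.

**Step 16**
Reactants: 29 C13 alcohol; 30 2-nitrobenzenesulfonamide
Product: 31 C13 N-(2-nitrophenylsulfonyl)amine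
Conditions: 30 (4 equiv), PPh3 (1.2 equiv), DIAD (1.2 equiv), THF, 0 °C to rt
Reagents that add atoms: none
Why: Fukuyama–Mitsunobu alkylation; at this stoichiometry only the primary C13–OH should be activated, the C1 oxygen is silylated and cannot form a cyclic ether, and the excess of the acidic sulfonamide suppresses double alkylation while bringing in N12.

**Step 17**
Reactants: 31 bis-silyl ether sulfonamide
Product: 32 tetraol sulfonamide (C1, C3, C9 and C11 hydroxyls free)
Conditions: HF·pyridine, pyridine, THF, 0 °C to rt
Reagents that add atoms: none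
Why: Fluoride cleavage of both silyl ethers in a buffered, mildly acidic medium should avoid retro-aldol cleavage and dehydration of the C9 aldol unit.

**Step 18**
Reactants: 32 tetraol sulfonamide
Product: 33 N-Ns azonane triol (ring C closed through N12–C11)
Conditions: PPh3, DIAD (slow addition), toluene–THF, 0.002 M, rt
Reagents that add atoms: none
Why: Intramolecular Fukuyama–Mitsunobu reaction, a well-used closure for medium-ring amines; the primary C11–OH is activated first, the deprotonated sulfonamide is the only competent nucleophile, and the two chains sit on adjacent atoms of ring B, which shortens the distance between the ends.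

**Step 19**
Reactants: 33 N-Ns azonane triol
Product: 35 N-Ns (E)-enone diacetate, via triacetate 34 (not isolated)
Conditions: Ac2O, Et3N, DMAP, CH2Cl2, rt to 35 °C; then DBU, 0 °C
Reagents that add atoms: acetic anhydride, CC(=O)OC(C)=O
Why: DMAP-catalysed acetylation of all three hydroxyls (the tertiary one included) is followed by E1cB loss of the C9 acetate, the only one β to a carbonyl; since C8 and C9 are members of the nine-membered ring, the alkene should form with C16 and C10 cis, which is the (E)-enone of the target.

**Step 20**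
Reactants: 35 N-Ns enone diacetate
Product: 36 target CNP0120442.1
Conditions: PhSH, K2CO3, MeCN, rt
Reagents that add atoms: none
Why: Fukuyama denosylation, in which thiolate adds to the nitroarene (Meisenheimer complex), SO2 is lost and the secondary amine is released under conditions too mild for acetate cleavage; thiolate addition to the hindered enone is reversible.

**Compound list**

1 | 5-(benzyloxy)pentan-1-ol | OCCCCCOCc1ccccc1 | starting material
2 | 5-(benzyloxy)pentanal | O=CCCCCOCc1ccccc1 | intermediate
3 | tert-butyl bromoacetate | CC(C)(C)OC(=O)CBr | starting material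
4 | (E)-N,N-diisobutyl-5-(benzyloxy)pent-1-en-1-amine | CC(C)CN(CC(C)C)/C=C/CCCOCc1ccccc1 | intermediate
5 | tert-butyl 6-(benzyloxy)-3-formylhexanoate (racemic) | O=CC(CC(=O)OC(C)(C)C)CCCOCc1ccccc1 | intermediate
6 | methyl vinyl ketone | CC(=O)C=C | starting material
7 | tert-butyl 6-(benzyloxy)-3-formyl-3-(3-oxobutyl)hexanoate (racemic) | CC(=O)CCC(C=O)(CC(=O)OC(C)(C)C)CCCOCc1ccccc1 | intermediate
8 | tert-butyl 2-{1-[3-(benzyloxy)propyl]-4-oxocyclohex-2-en-1-yl}acetate (racemic) | CC(C)(C)OC(=O)CC1(CCCOCc2ccccc2)C=CC(=O)CC1 | intermediate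
9 | lithium cross-conjugated dienolate of 8 | [Li+].[O-]C1=CCC(CC(=O)OC(C)(C)C)(CCCOCc2ccccc2)C=C1 | intermediate
10 | tert-butyl 2-{1-[3-(benzyloxy)propyl]-4-oxocyclohexa-2,5-dien-1-yl}acetate | CC(C)(C)OC(=O)CC1(CCCOCc2ccccc2)C=CC(=O)C=C1 | intermediate
11 | 2-{1-[3-(benzyloxy)propyl]-4-oxocyclohexa-2,5-dien-1-yl}acetic acid | OC(=O)CC1(CCCOCc2ccccc2)C=CC(=O)C=C1 | intermediate
12 | Meldrum's acid | CC1(C)OC(=O)CC(=O)O1 | starting material
13 | benzyl alcohol | OCc1ccccc1 | starting material
14 | 5-acyl Meldrum's acid of 11 (enol form) | CC1(C)OC(=O)C(=C(O)CC2(CCCOCc3ccccc3)C=CC(=O)C=C2)C(=O)O1 | intermediate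
15 | benzyl 4-{1-[3-(benzyloxy)propyl]-4-oxocyclohexa-2,5-dien-1-yl}-3-oxobutanoate (achiral) | O=C(CC(=O)CC1(CCCOCc2ccccc2)C=CC(=O)C=C1)OCc1ccccc1 | intermediate
16 | cis-fused bicyclic enone β-keto benzyl ester (H5 and C15 chain α) | C1=CC(=O)C[C@H]2[C@H](C(=O)OCc3ccccc3)C(=O)C[C@]21CCCOCc1ccccc1 | intermediate
17 | lithium enolate of 16 (C6=C7–O−) | [Li+].C1=CC(=O)C[C@H]2C(C(=O)OCc3ccccc3)=C([O-])C[C@]21CCCOCc1ccccc1 | intermediate
18 | allylic alcohol, C3–OH β | C1=C[C@@H](O)C[C@H]2[C@H](C(=O)OCc3ccccc3)C(=O)C[C@]21CCCOCc1ccccc1 | intermediate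
19 | C1–C2 β-epoxide, C3–OH β | [C@H]12O[C@H]1[C@@H](O)C[C@H]3[C@H](C(=O)OCc4ccccc4)C(=O)C[C@]32CCCOCc1ccccc1 | intermediate
20 | C1–C2 β-epoxy C3 ketone | [C@H]12O[C@H]1C(=O)C[C@H]3[C@H](C(=O)OCc4ccccc4)C(=O)C[C@]32CCCOCc1ccccc1 | intermediate
21 | β-hydroxy ketone, C1–OH β | O[C@H]1CC(=O)C[C@H]2[C@H](C(=O)OCc3ccccc3)C(=O)C[C@]21CCCOCc1ccccc1 | intermediate
22 | C1–OTBS ketone | CC(C)(C)[Si](C)(C)O[C@H]1CC(=O)C[C@H]2[C@H](C(=O)OCc3ccccc3)C(=O)C[C@]21CCCOCc1ccccc1 | intermediate
23 | lithium enolate of 22 | [Li+].CC(C)(C)[Si](C)(C)O[C@H]1CC(=O)C[C@H]2C(C(=O)OCc3ccccc3)=C([O-])C[C@]21CCCOCc1ccccc1 | intermediate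
24 | tertiary alcohol, C3–OH β, C3–CH3 α | CC(C)(C)[Si](C)(C)O[C@H]1C[C@@](C)(O)C[C@H]2[C@H](C(=O)OCc3ccccc3)C(=O)C[C@]21CCCOCc1ccccc1 | intermediate
25 | 3-(tert-butyldimethylsilyloxy)propanal | O=CCCO[Si](C)(C)C(C)(C)C | starting material
26 | trilithium salt of 24 (C3 alkoxide and C6/C8 dianion) | [Li+].[Li+].[Li+].CC(C)(C)[Si](C)(C)O[C@H]1C[C@@](C)([O-])C[C@H]2C(=C([O-])OCc3ccccc3)C([O-])=C[C@]21CCCOCc1ccccc1 | intermediate
27 | C8 aldol adduct (epimers at C6, C8, C9) | CC(C)(C)[Si](C)(C)O[C@H]1C[C@@](C)(O)C[C@H]2C(C(=O)OCc3ccccc3)C(=O)C(C(O)CCO[Si](C)(C)C(C)(C)C)[C@]21CCCOCc1ccccc1 | intermediate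
28 | β-keto acid with free C13–OH (epimers at C6, C8, C9) | CC(C)(C)[Si](C)(C)O[C@H]1C[C@@](C)(O)C[C@H]2C(C(=O)O)C(=O)C(C(O)CCO[Si](C)(C)C(C)(C)C)[C@]21CCCO | intermediate
29 | decarboxylated ketone, C13–OH free (epimers at C8, C9) | CC(C)(C)[Si](C)(C)O[C@H]1C[C@@](C)(O)C[C@H]2CC(=O)C(C(O)CCO[Si](C)(C)C(C)(C)C)[C@]21CCCO | intermediate
30 | 2-nitrobenzenesulfonamide | NS(=O)(=O)c1ccccc1[N+](=O)[O-] | starting material
31 | C13 NH–Ns sulfonamide (epimers at C8, C9) | CC(C)(C)[Si](C)(C)O[C@H]1C[C@@](C)(O)C[C@H]2CC(=O)C(C(O)CCO[Si](C)(C)C(C)(C)C)[C@]21CCCNS(=O)(=O)c1ccccc1[N+](=O)[O-] | intermediate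
32 | tetraol sulfonamide (epimers at C8, C9) | O[C@H]1C[C@@](C)(O)C[C@H]2CC(=O)C(C(O)CCO)[C@]21CCCNS(=O)(=O)c1ccccc1[N+](=O)[O-] | intermediate
33 | N-Ns azonane triol (epimers at C8, C9) | O[C@H]1C[C@@](C)(O)C[C@H]2CC(=O)C3C(O)CCN(S(=O)(=O)c4ccccc4[N+](=O)[O-])CCC[C@@]321 | intermediate
34 | N-Ns azonane triacetate (epimers at C8, C9) | CC(=O)O[C@H]1C[C@@](C)(OC(C)=O)C[C@H]2CC(=O)C3C(OC(C)=O)CCN(S(=O)(=O)c4ccccc4[N+](=O)[O-])CCC[C@@]321 | intermediate
35 | N-Ns (E)-enone diacetate | CC(=O)O[C@H]1C[C@@](C)(OC(C)=O)C[C@H]2CC(=O)/C3=C/CCN(S(=O)(=O)c4ccccc4[N+](=O)[O-])CCC[C@@]321 | intermediate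
36 | CNP0120442.1 | CC(=O)O[C@H]1C[C@@](C)(OC(C)=O)C[C@H]2CC(=O)/C3=C/CCNCCC[C@@]321 | target

**Totals and risks**

Total step count: 20. Longest linear sequence: 20 steps, from 1.

**Step 7.** The catalyst may discriminate poorly between the two enone arms, or an uncatalysed background closure may erode the enantiomeric purity. The fallback replaces catalyst control by auxiliary control and sets out from acid 11.

- The acyl Meldrum's acid 14 is heated with (−)-8-phenylmenthol in place of benzyl alcohol. This gives the 8-phenylmenthyl dienone β-keto ester F1.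
- Catalytic Cs2CO3 in toluene closes ring B through the same C5–C6 bond to two cis-fused diastereomers.
- The cis-fused 8-phenylmenthyl keto ester F2, which has the C5/C16 configuration of 16, is separated from them by chromatography or crystallization.
- DMAP-catalysed transesterification of F2 with benzyl alcohol in refluxing toluene returns to the route at 16.

**Step 13.** Equatorial attack may compete, which would give poor facial selectivity. MeLi may also act as a base and trigger loss of the C1 silyloxy group by β-elimination. The fallback builds the carbinol in two stages and sets out from 22.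

- Dimethylsulfonium methylide is made from Me3SI and NaH in DMSO–THF at 0 °C. Two equivalents are used, and the first is spent on the β-keto ester.
- In a Corey–Chaykovsky reaction this small ylide adds irreversibly along the axial trajectory. It should give the C3 spiro-epoxide F3 with CH2 α and O β.
- After renewed enolate protection with LiN(SiMe3)2, LiBHEt3 opens the oxirane at its CH2 terminus and the route is rejoined at 24.

**Step 18.** Intermolecular alkylation (oligomerization) may outrun the slow nine-membered closure. The phosphonium reagent may also activate the C9–OH and dehydrate the aldol unit before the ring exists. The fallback uses the nitrogen as a linchpin between two electrophilic termini and sets out from 29.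

- PPTS in MeOH removes only the primary silyl group and gives the C11,C13-diol F4.
- MsCl and Et3N at −40 °C give the bis-mesylate F5.
- Compound 30 with Cs2CO3 and Bu4NI in dilute MeCN at 50 °C is alkylated twice, and the ring closes at whichever C–N bond forms second. This gives the C1-silylated N-Ns azonane F6.
- HF·pyridine then returns to the route at 33.

**Further compounds**

F1 | step 7 | (−)-8-phenylmenthyl 4-{1-[3-(benzyloxy)propyl]-4-oxocyclohexa-2,5-dien-1-yl}-3-oxobutanoate | CC(C)(c1ccccc1)[C@@H]1CC[C@@H](C)C[C@H]1OC(=O)CC(=O)CC1(CCCOCc2ccccc2)C=CC(=O)C=C1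
F2 | step 7 | cis-fused bicyclic enone β-keto ester as its (−)-8-phenylmenthyl ester, C5/C16 as in 16 | C1=CC(=O)C[C@H]2[C@H](C(=O)O[C@@H]3C[C@H](C)CC[C@H]3C(C)(C)c3ccccc3)C(=O)C[C@]21CCCOCc1ccccc1
F3 | step 13 | C3 spiro-epoxide of 22 (CH2 α, O β) | CC(C)(C)[Si](C)(C)O[C@H]1C[C@@]3(OC3)C[C@H]2[C@H](C(=O)OCc3ccccc3)C(=O)C[C@]21CCCOCc1ccccc1
F4 | step 18 | C11,C13-diol with C1–OTBS kept (epimers at C8, C9) | CC(C)(C)[Si](C)(C)O[C@H]1C[C@@](C)(O)C[C@H]2CC(=O)C(C(O)CCO)[C@]21CCCO
F5 | step 18 | C11,C13-bis-mesylate (epimers at C8, C9) | CC(C)(C)[Si](C)(C)O[C@H]1C[C@@](C)(O)C[C@H]2CC(=O)C(C(O)CCOS(C)(=O)=O)[C@]21CCCOS(C)(=O)=O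
F6 | step 18 | N-Ns azonane with C1–OTBS (epimers at C8, C9) | CC(C)(C)[Si](C)(C)O[C@H]1C[C@@](C)(O)C[C@H]2CC(=O)C3C(O)CCN(S(=O)(=O)c4ccccc4[N+](=O)[O-])CCC[C@@]321
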